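Decide first to count Zb, not to watch the clock. Each Za that reacts takes at least one Zb, so the charges draw a ceiling before any rate is known.

| flask | Za | Zb | remark | time |
|---|---|---|---|---|
| south-east | 1.5 M | 0.75 M | the very flask that is asked about, followed so far |  |
| north | 2.2 M | 0.75 M | run made earlier |  |
| flask | 1.5 M | 0.750 M |  | 15 d |

- south-east (time / h: Za / %, Ze / %): 8.00: 58.3, 4.2; 15.0: 58.1, 0.8; 20.0: 56.9, 0.4; 30.0: 58.3, 2.5
- north (time / d: Za / %, Ze / %): 1.25: 68.0, 1.4; 4.00: 67.3, 2.4; 6.00: 69.7, 0.1; 10.0: 67.3, 1.5

(readings scatter by 1 percentage point)

- what was read earlier has a scatter of 1 percentage point, one standard deviation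
- the reaction counts as stopped when no species that holds the Za changes by six tenths of a point or more over the second half of the time

- the state of affairs at 15 d: stopped, and by what, or still going (it is still moving / forward and back rates have come level / all of Za has reacted)
- how much of the Za has reacted by 15 d
- how much Ze there is at 15 d, in percent of the Za charged
- how much Zd there is at 15 d, in percent of the Za charged
- how much Zf there is at 15 d, in percent of the Za charged

Your ceiling here is B = 50.0 %. B is the budget, the Zb charged divided by the Za charged. It lies below the whole Za, so Zb is the limiting reagent. Let R be the mean reacted share, read from the Za readings, and set it against B for each run: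

South-east: B = 50.0 %, R = 42.1 %, gap B − R = 7.9 percentage points

North: B = 34.1 %, R = 31.9 %, gap B − R = 2.2 points

Now draw the curve for the south-east flask. Reacted Za starts steeply, for it already stands on its level at the first reading, 8.00 h. So the knee lies earlier, and the curve bends off below B. It then runs flat to 30.0 h, and the north run stays flat to 10.0 d. Za remains in both, so I expect this flask to stop by balance at 15 d, with R as its conversion.

In the south-east flask, the gap is Zb spent on further exchanges or left over. Ze reads 1.98 % on average there and takes one extra Zb each. Zf takes two extra. So if no Zb is left over, these scattered readings put Zf near 2.96 % and Zd near 37.2 %, as estimates and not bounds.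

The forecast, with “Zb caps the exchanges”, gives forward and back rates have come level, conversion 42 %, Ze 2 %, Zd 38 % and Zf 2 %.

The flask gives forward and back rates have come level, conversion 42.6 %, Ze 1.63 %, Zd 38.1 % and Zf 2.11 %.

    Zf + Zb ⇌ Zc + Zg (K = 0.412, k = 5.26 × 10⁻⁴ /M/s)
    Ze + Zb ⇌ Zc + Zf (K = 84.6, k = 0.00128 /M/s)
    Zd + Zb ⇌ Zc + Ze (K = 2.80, k = 0.00412 /M/s)
    Ze ⇌ Zh (K = 0.450, k = 3.68 × 10⁻⁴ /s)
    Za + Zb ⇌ Zc + Zd (K = 43.4, k = 0.00143 /M/s)

In this flask the gap is 7.4 points, and 1.5 % of the Zb charge is left. Now take the neighbour with 2.5 M of Za. Its budget is 30.0 %, below the north run's. The gap narrowed from south-east to north as Za rose, so expect the conversion just under that budget. It reacts to 27.9 %, a gap of 2.1 points, narrower than this flask's. That neighbour holds 26.6 % of Zd at 15.0 d.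

The numbers in the tables were generated by integration from invented constants, noise included.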